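**Plan**

1. The target is the all-exo furofuran (2,6-diaryl-3,7-dioxabicyclo[3.3.0]octane), 7R,8S,7'R,8'S in lignan numbering (unprimed = syringyl half, primed = trimethoxyphenyl half). The phenol is carried as a TIPS ether.
2. Cuts: first the O–C7' bond together with the C8–C8' bond, then the C9'–O ether bond, then the epoxide oxygen on C8/C9 and the C7–C8 bond.
3. Enabling feature: in ring C8–C9–O–C7'–C8' the oxygen on C9 is β to bridgehead C8, so C8/C9/O can be stored as an epoxide that trivalent titanium opens to a C8 radical. Ring O–C7–C8–C8'–C9' is then the 5-exo product of a 3-oxahex-5-enyl radical, and C7' is benzylic to an electron-rich arene, so the radical left there can be oxidised and captured by the same oxygen.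
4. Forward: aldehyde → vinyl carbinol → epoxy alcohol (Sharpless kinetic resolution) → cinnamyl ether → one-flask Cp2TiCl/I2 cascade (ring O–C7–C8–C8'–C9' first, ring C8–C9–O–C7'–C8' last) → desilylation.
5. Stereochemistry: C7 from the kinetic resolution; C8 and C8' from the chair-like 5-exo transition state directed by C7; C7' from exo closure on the convex face of the cis-fused bicycle.

Key step: step 7

Remark: the descriptor at C7 changes from R (allylic alcohol) to S (epoxides) and back to R (bicycle) only because the ranking of its neighbours changes; the spatial arrangement is the same throughout.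

**Route**

Step 1
Reactants: 1 syringaldehyde (4-hydroxy-3,5-dimethoxybenzaldehyde)
Product: 2 3,5-dimethoxy-4-(triisopropylsilyloxy)benzaldehyde
Conditions: TIPSCl, imidazole, DMAP (cat.), DMF, rt
Reagents that add atoms: triisopropylsilyl chloride, CC(C)[Si](Cl)(C(C)C)C(C)C
Why: Imidazole-promoted silylation of the phenol (silyl ether protection) should give a hindered aryl silyl ether that is stable to the Grignard reagent, to alkoxide in THF, to titanium reagents and to iodine, and that fluoride removes at the end without harm to the benzylic ethers.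

Step 2
Reactants: 2 3,5-dimethoxy-4-(triisopropylsilyloxy)benzaldehyde
Product: 3 racemic 1-[3,5-dimethoxy-4-(triisopropylsilyloxy)phenyl]prop-2-en-1-ol
Conditions: CH2=CHMgBr, THF, −78 to 0 °C; then sat. aq NH4Cl
Reagents that add atoms: vinylmagnesium bromide, C=C[Mg]Br
Why: Grignard 1,2-addition to the aldehyde forms the C7–C8 bond and the allylic alcohol needed for a directed epoxidation; the carbinol centre C7 forms as a racemate and is resolved in step 3.

Step 3
Reactants: 3 racemic 1-[3,5-dimethoxy-4-(triisopropylsilyloxy)phenyl]prop-2-en-1-ol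
Product: 4 (S)-[3,5-dimethoxy-4-(triisopropylsilyloxy)phenyl][(2R)-oxiran-2-yl]methanol (erythro)
Conditions: Ti(OiPr)4 (0.2 equiv), L-(+)-DIPT (0.24 equiv), TBHP (0.45 equiv), 4 Å MS, CH2Cl2, −20 °C
Reagents that add atoms: tert-butyl hydroperoxide, CC(C)(C)OO
Why: Sharpless kinetic resolution (asymmetric epoxidation of a secondary allylic alcohol by the catalyst formed from Ti(OiPr)4 and L-(+)-DIPT) should epoxidise the (R)-enantiomer of 3 much faster than the (S)-enantiomer and give the erythro epoxy alcohol, so that C7 is selected by the chiral catalyst and the epoxide carbon C8 by the matched catalyst–substrate pair, while the unreacted (S)-alcohol is removed by chromatography.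

Step 4
Reactants: 5 methyl (E)-3-(3,4,5-trimethoxyphenyl)prop-2-enoate
Product: 6 (E)-3-(3,4,5-trimethoxyphenyl)prop-2-en-1-ol
Conditions: iBu2AlH, CH2Cl2, −78 °C; then aq KNaC4H4O6 (potassium sodium tartrate)
Reagents that add atoms: none
Why: 1,2-Reduction of the α,β-unsaturated ester with iBu2AlH at low temperature (ester to allylic alcohol reduction) should leave the E double bond untouched.

Step 5
Reactants: 6 (E)-3-(3,4,5-trimethoxyphenyl)prop-2-en-1-ol
Product: 7 5-[(E)-3-bromoprop-1-enyl]-1,2,3-trimethoxybenzene
Conditions: PBr3, Et2O, 0 °C; used crude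
Reagents that add atoms: phosphorus tribromide, BrP(Br)Br
Why: Bromination of the primary allylic alcohol with PBr3 (SN2 on the phosphite intermediate) should give the linear E cinnamyl bromide, which is the conjugated and thermodynamically preferred allylic isomer.

Step 6
Reactants: 4 (S)-[3,5-dimethoxy-4-(triisopropylsilyloxy)phenyl][(2R)-oxiran-2-yl]methanol; 7 5-[(E)-3-bromoprop-1-enyl]-1,2,3-trimethoxybenzene
Product: 8 (2R)-2-[(S)-[3,5-dimethoxy-4-(triisopropylsilyloxy)phenyl]{[(E)-3-(3,4,5-trimethoxyphenyl)prop-2-enyl]oxy}methyl]oxirane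
Conditions: NaH, THF, 0 °C; then 7, nBu4NI (cat.), 0 °C to rt
Reagents that add atoms: none
Why: Williamson ether synthesis, in which the sodium alkoxide of 4 attacks the primary allylic bromide in an SN2 reaction at C9', joins the two halves without touching C7 or the epoxide, THF at low temperature being chosen to keep Payne rearrangement and silyl transfer slow.

Step 7
Reactants: 8 (2R)-2-[(S)-[3,5-dimethoxy-4-(triisopropylsilyloxy)phenyl]{[(E)-3-(3,4,5-trimethoxyphenyl)prop-2-enyl]oxy}methyl]oxirane
Product: 11 [4-[(1R,3aS,4R,6aS)-4-(3,4,5-trimethoxyphenyl)tetrahydro-1H,3H-furo[3,4-c]furan-1-yl]-2,6-dimethoxyphenoxy]tri(propan-2-yl)silane, via benzylic Cp2Ti(Cl) species 9 (not isolated), via benzylic iodide 10 (not isolated)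
Conditions: Cp2TiCl2 (2.5 equiv), Zn dust, THF, rt (gives Cp2TiCl), added dropwise to 8 in THF, rt; then I2 (1.5 equiv), THF, rt to 60 °C
Reagents that add atoms: none
Why: Cp2TiCl (trivalent titanium) transfers one electron to the terminal epoxide and cleaves its C8–O bond, which gives the more substituted C8 radical and the C9–O–titanium alkoxide; the C8 radical adds 5-exo-trig to C8' of the cinnamyl ether (ring O–C7–C8–C8'–C9', new C8–C8' bond), the resulting C7' benzylic radical is held by a second Cp2TiCl as benzylic titanium species 9, iodine turns this into benzylic iodide 10, and the titanium-bound C9 oxygen then displaces iodide at C7' in a 5-exo-tet cycloetherification with ion-pair character (ring C8–C9–O–C7'–C8', the last ring). The closest known reaction type is the Cp2TiCl-mediated reductive epoxide opening and radical cyclisation of epoxy allyl ethers with iodine termination, which is established for 2,6-diaryl-3,7-dioxabicyclo[3.3.0]octanes. C8 and C8' are controlled by C7 through the chair-like 5-exo transition state with the C7 aryl group pseudo-equatorial, which places the C9 arm trans to that aryl group and cis to the C7' arm on C8', the only arrangement from which a cis-fused second ring can form. C7' is controlled by the bicyclic framework: both epimers of 10 ionise easily next to the 3,4,5-trimethoxyphenyl ring and should close with the aryl group exo on the convex face, which is also the thermodynamic isomer. The step needs cyclisation of the C8 radical to be faster than its reduction by Cp2TiCl (which would end in β-elimination) and needs the benzylic centre to be functionalised rather than reduced; the styrene acceptor five atoms away, slow addition of Cp2TiCl and the electron-rich aryl group at C7' secure this, and because the epoxide stereocentre becomes a planar radical, only the C7 configuration from step 3 is carried into the product.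

Step 8
Reactants: 11 [4-[(1R,3aS,4R,6aS)-4-(3,4,5-trimethoxyphenyl)tetrahydro-1H,3H-furo[3,4-c]furan-1-yl]-2,6-dimethoxyphenoxy]tri(propan-2-yl)silane
Product: 12 4-[(1R,3aS,4R,6aS)-4-(3,4,5-trimethoxyphenyl)tetrahydro-1H,3H-furo[3,4-c]furan-1-yl]-2,6-dimethoxyphenol (CID53356312)
Conditions: nBu4NF, AcOH, THF, 0 °C
Reagents that add atoms: none
Why: Fluoride-induced cleavage of the aryl silicon–oxygen bond (silyl ether deprotection) should free the phenol, the acetic acid buffer protonating the phenoxide at once so that the p-hydroxybenzylic ether at C7 is not opened; no stereocentre is involved.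

**Compound list**

1 | syringaldehyde (4-hydroxy-3,5-dimethoxybenzaldehyde) | O=Cc1cc(OC)c(O)c(OC)c1 | starting material
2 | 3,5-dimethoxy-4-(triisopropylsilyloxy)benzaldehyde | O=Cc1cc(OC)c(O[Si](C(C)C)(C(C)C)C(C)C)c(OC)c1 | intermediate
3 | racemic 1-[3,5-dimethoxy-4-(triisopropylsilyloxy)phenyl]prop-2-en-1-ol | C=CC(O)c1cc(OC)c(O[Si](C(C)C)(C(C)C)C(C)C)c(OC)c1 | intermediate
4 | (S)-[3,5-dimethoxy-4-(triisopropylsilyloxy)phenyl][(2R)-oxiran-2-yl]methanol (erythro) | O[C@@H](c1cc(OC)c(O[Si](C(C)C)(C(C)C)C(C)C)c(OC)c1)[C@H]1CO1 | intermediate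
5 | methyl (E)-3-(3,4,5-trimethoxyphenyl)prop-2-enoate | COC(=O)/C=C/c1cc(OC)c(OC)c(OC)c1 | starting material
6 | (E)-3-(3,4,5-trimethoxyphenyl)prop-2-en-1-ol | OC/C=C/c1cc(OC)c(OC)c(OC)c1 | intermediate
7 | 5-[(E)-3-bromoprop-1-enyl]-1,2,3-trimethoxybenzene | BrC/C=C/c1cc(OC)c(OC)c(OC)c1 | intermediate
8 | (2R)-2-[(S)-[3,5-dimethoxy-4-(triisopropylsilyloxy)phenyl]{[(E)-3-(3,4,5-trimethoxyphenyl)prop-2-enyl]oxy}methyl]oxirane | COc1cc(/C=C/CO[C@@H](c2cc(OC)c(O[Si](C(C)C)(C(C)C)C(C)C)c(OC)c2)[C@H]2CO2)cc(OC)c1OC | intermediate
9 | benzylic Cp2Ti(Cl) species, not isolated: (2R,3S,4S)-2-[3,5-dimethoxy-4-(triisopropylsilyloxy)phenyl]oxolane with CH2O–Ti(Cl)Cp2 at C3 and CH[Ti(Cl)Cp2](3,4,5-trimethoxyphenyl) at C4 (tetravalent titanium at both centres; both C7' epimers) | COc1cc([C@@H]2OC[C@@H](C([Ti](Cl)(C3C=CC=C3)C3C=CC=C3)c3cc(OC)c(OC)c(OC)c3)[C@H]2CO[Ti](Cl)(C2C=CC=C2)C2C=CC=C2)cc(OC)c1O[Si](C(C)C)(C(C)C)C(C)C | intermediate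
10 | benzylic iodide, not isolated: Cp2Ti(Cl) alkoxide (tetravalent titanium) of [(2R,3S,4S)-2-[3,5-dimethoxy-4-(triisopropylsilyloxy)phenyl]-4-[iodo(3,4,5-trimethoxyphenyl)methyl]oxolan-3-yl]methanol (both C7' epimers) | COc1cc([C@@H]2OC[C@@H](C(I)c3cc(OC)c(OC)c(OC)c3)[C@H]2CO[Ti](Cl)(C2C=CC=C2)C2C=CC=C2)cc(OC)c1O[Si](C(C)C)(C(C)C)C(C)C | intermediate
11 | [4-[(1R,3aS,4R,6aS)-4-(3,4,5-trimethoxyphenyl)tetrahydro-1H,3H-furo[3,4-c]furan-1-yl]-2,6-dimethoxyphenoxy]tri(propan-2-yl)silane | COc1cc([C@@H]2OC[C@@H]3[C@H]2CO[C@H]3c2cc(OC)c(OC)c(OC)c2)cc(OC)c1O[Si](C(C)C)(C(C)C)C(C)C | intermediate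
12 | 4-[(1R,3aS,4R,6aS)-4-(3,4,5-trimethoxyphenyl)tetrahydro-1H,3H-furo[3,4-c]furan-1-yl]-2,6-dimethoxyphenol (CID53356312) | COc1cc([C@@H]2OC[C@@H]3[C@H]2CO[C@H]3c2cc(OC)c(OC)c(OC)c2)cc(OC)c1O | target

**Step count and risks**

Total step count: 8. Longest linear sequence: 6 steps (steps 1, 2, 3, 6, 7, 8 from syringaldehyde); steps 4 and 5 form the side branch.

Steps most likely to fail:

Step 7. The 5-exo radical addition may proceed with incomplete facial control at C8', or the radicals may be reduced too early (the C8 radical before it cyclises, the C7' radical by hydrogen abstraction before iodination), so that the second ring does not close. The fallback separates C–C from C–O bond formation and sets only one stereocentre in the radical step. It sets out from compound 4: O-propargylation (NaH, propargyl bromide, THF, 0 °C) should give the propargyl ether F1. Sonogashira coupling with 5-iodo-1,2,3-trimethoxybenzene (PdCl2(PPh3)2 as divalent palladium precatalyst, CuI, Et3N, THF, rt) should give the aryl alkyne F2. Cp2TiCl (from Cp2TiCl2 and Zn, THF, rt; dilute aqueous acid quench) opens the epoxide and the C8 radical closes 5-exo-dig onto the alkyne, the vinyl radical taking hydrogen from THF, to give the benzylidene tetrahydrofuran alcohol F3 with the C9 arm trans to the C7 aryl group. Acid-catalysed intramolecular hydroalkoxylation of the electron-rich styrene (camphorsulfonic acid, CH2Cl2, 0 °C to rt) then closes ring C8–C9–O–C7'–C8' through the C7' benzylic cation, the cis ring fusion and the exo aryl group being the thermodynamic outcome, and the route is rejoined at compound 11.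

Step 3. Epoxidation of the terminal vinyl group may be slow and the rate difference between the enantiomers too small, so that the epoxy alcohol is collected with insufficient enantiomeric purity at a useful conversion. The fallback separates resolution from epoxidation and sets out from compound 3: enzymatic acylation (immobilised Candida antarctica lipase B, vinyl acetate, MTBE, rt) should acylate the (R)-enantiomer selectively to give the allylic acetate F4, which is separated from the untouched (S)-alcohol. Methanolysis (K2CO3, MeOH, 0 °C) gives the (R)-allylic alcohol F5. Its matched Sharpless epoxidation, run to full conversion (Ti(OiPr)4, L-(+)-DIPT, TBHP, 4 Å MS, CH2Cl2, −20 °C), returns the route at compound 4.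

Step 6. The epoxy alkoxide may undergo Payne rearrangement before it is alkylated, the aryl silyl group may be transferred to the alkoxide, or the electron-rich cinnamyl bromide may decompose by ionisation. The fallback avoids a free alkali alkoxide and the bromide and sets out from compound 6: acetylation (Ac2O, pyridine, DMAP, CH2Cl2, rt) gives the cinnamyl acetate F6. Tsuji–Trost allylic etherification of the zinc alkoxide of 4 (Et2Zn 0.5 equiv, then F6, Pd(OAc)2 (cat.), 2-(di-tert-butylphosphino)biphenyl, NH4OAc (cat.), THF, rt; zerovalent palladium forms in the flask) should give the linear E ether through the π-allyl palladium intermediate, and the route is rejoined at compound 8.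

Further compounds
F1 | step 7 | (2R)-2-[(S)-[3,5-dimethoxy-4-(triisopropylsilyloxy)phenyl](prop-2-ynyloxy)methyl]oxirane | C#CCO[C@@H](c1cc(OC)c(O[Si](C(C)C)(C(C)C)C(C)C)c(OC)c1)[C@H]1CO1
F2 | step 7 | (2R)-2-[(S)-[3,5-dimethoxy-4-(triisopropylsilyloxy)phenyl]{[3-(3,4,5-trimethoxyphenyl)prop-2-ynyl]oxy}methyl]oxirane | COc1cc(C#CCO[C@@H](c2cc(OC)c(O[Si](C(C)C)(C(C)C)C(C)C)c(OC)c2)[C@H]2CO2)cc(OC)c1OC
F3 | step 7 | [(2R,3S)-2-[3,5-dimethoxy-4-(triisopropylsilyloxy)phenyl]-4-[(3,4,5-trimethoxyphenyl)methylidene]oxolan-3-yl]methanol (E/Z mixture) | COc1cc([C@@H]2OCC(=Cc3cc(OC)c(OC)c(OC)c3)[C@H]2CO)cc(OC)c1O[Si](C(C)C)(C(C)C)C(C)C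
F4 | step 3 | (R)-1-[3,5-dimethoxy-4-(triisopropylsilyloxy)phenyl]prop-2-enyl acetate | C=C[C@@H](OC(C)=O)c1cc(OC)c(O[Si](C(C)C)(C(C)C)C(C)C)c(OC)c1
F5 | step 3 | (R)-1-[3,5-dimethoxy-4-(triisopropylsilyloxy)phenyl]prop-2-en-1-ol | C=C[C@@H](O)c1cc(OC)c(O[Si](C(C)C)(C(C)C)C(C)C)c(OC)c1
F6 | step 6 | (E)-3-(3,4,5-trimethoxyphenyl)prop-2-enyl acetate | CC(=O)OC/C=C/c1cc(OC)c(OC)c(OC)c1
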